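I have to choose one change for the next flask at 0.20 M, and the choice depends on whether the flat target in the earlier runs is an end or a balance.

| setting | ochre | amber | flask |
|---|---|---|---|
| solid substrate | 0.10 M | 0.15 M | 0.20 M |
| gas phase | 6.9 mM (held) | 6.9 mM (held) | 6.9 mM (held) |
| remark | run made earlier | run made earlier |  |
| time |  |  | 2.0 h |

| run | time / min | target / % | solid substrate / % |
|---|---|---|---|
| ochre | 6.00 | 1.5 | 50.2 |
| ochre | 10.0 | 4.5 | 24.9 |
| ochre | 20.0 | 11.6 | 0.3 |
| ochre | 40.0 | 20.7 | 0.8 |
| ochre | 80.0 | 23.9 | 0.4 |
| amber | 15.0 | 4.8 | 35.9 |
| amber | 30.0 | 13.0 | 7.2 |
| amber | 40.0 | 16.9 | 0 |
| amber | 60.0 | 22.0 | 0 |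
| amber | 80.0 | 23.4 | 0.6 |

(scatter of a reading: 0.5 percentage points)

- as a solid, counted per litre of solution: solid substrate
- at the start none of the gas is dissolved
- on the list of suspects stand: dissolved gas <-> dormant form; solid substrate <-> starting material; starting material + dissolved gas -> target; target <-> isomer of the product; gas phase <-> dissolved gas
- at the start none of the solid substrate is in solution

- amount of target at 2.0 h, in percent of the solid substrate charged
- the change that raises the amount of target at 2.0 h, in percent of the solid substrate charged most ("none" if none brings more than 2 percentage points) (oak / alder / ash / elm / none)
- amount of target at 2.0 h, in percent of the solid substrate charged, after alder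

- oak: doubling the saturation concentration of gas phase, all else as stated
- alder: doubling the dissolution coefficient of the solid substrate, all else as stated
- ash: doubling the solubility of the solid substrate, all else as stated
- elm: doubling the transfer coefficient of the gas phase, all else as stated

Target forms from starting material and dissolved gas. I treat gas uptake as quick, with dissolved gas near 6.9 mM, so the making is pseudo-first-order in starting material. I define κ, the making coefficient, as the rise of target per minute divided by the share of the charge present as starting material. Between 10.0 min and 20.0 min the ochre run gains 7.1 percentage points with on average about 79.4% of the charge neither solid nor target, which I count as starting material, so I read κ = 0.00895 min⁻¹. Its time constant 1/κ is 112 min, close to the 2.0 h of this flask. With the whole charge counted as starting material from the beginning, κ reckons about 51.1% made by 80.0 min in the ochre run, more than the 23.9% that target reads there. So I read the difference as passed on to isomer of the product, and the flat target as making balanced by loss. Making scales with dissolved gas, so I choose oak and expect target near 23.9%.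

The forecast gives 24% (22.8% to 25%), 24.2% (23.2% to 25.2%) after alder, and as best change none: “The equilibrium stays put”. On the best change we part.

The simulation gives 23.1%, 23.0% after alder, and oak as best: oak adds 3.9 points, elm 0.79 points, alder −0.078 points, ash −0.24 points.

    dissolved gas ⇌ dormant form (K = 39.0, k = 0.0490 min⁻¹)
    solid substrate ⇌ starting material, rate k2*(cs2 - [starting material]) while solid is left; crystals form when [starting material] > cs2 (solubility = 0.140 M, k = 0.0750 min⁻¹)
    starting material + dissolved gas → target (k = 1.90 L mol⁻¹ min⁻¹)
    target ⇌ isomer of the product (K = 5.10, k = 0.0280 min⁻¹)
    gas phase ⇌ dissolved gas, rate k5*(csat - [dissolved gas]) (kL = 1.20 min⁻¹)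

Target in this flask stands low mainly because it passes on into isomer of the product: with that passing taken away, target reads 64.7% instead of 23.1%. κ on the 35.3% starting material still in this flask at 2.00 h gives 0.00316 min⁻¹, a share of the charge per minute, as new target. In the neighbour with 0.80 M of solid substrate, κ acting on its end share of 15.3% starting material, taken as held for 2.0 h, gives about 16.4% made; computed, target and isomer of the product together reach 17.8%.

The readings were computed for an exercise; the scatter is artificial.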